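**Plan**

1. Retrosynthesis: the three acyl–oxygen bonds are cut first (propanoyl on O4, acetyl on O3, 2-methylbutanoyl on O5). Then the bond from C1 to its carboxyl carbon is cut and the C5 oxygen is re-bridged to C2. Last, the ring bonds C2–C3 and C4–C5 are cut, which leaves furan 1 and vinylene carbonate 2.
2. Enabling feature: in the cyclohexene ring, C2–C1–C6–C5 with the oxygen on C5 are a furan in disguise (the C5–O bond and the C1=C2 alkene are what remains of a C2–O–C5 bridge). The cis C3/C4 dioxygen pair is vinylene carbonate in disguise, and without the carboxyl carbon the adduct 3 is meso.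
3. Forward: Diels–Alder of 1 and 2 closes the carbocycle as the oxa-bridged 3. Hydroformylation adds the carboxyl carbon (4), oxidation (5) and esterification (6) follow, base opens the bridge (7) and methanolysis frees methyl shikimate 8.
4. The three hydroxyls are then told apart: 3,4-orthoacetate 9, acylation of O5 with (R)-2-methylbutanoic acid 10 (giving 11), axial-selective orthoester opening to the 3-acetate 12, and propanoylation of O4 to the target 13.
5. Stereochemistry: 3,4-cis and 4,5-trans come from the suprafacial endo cycloaddition. The absolute configuration comes from the enantiotopos-selective hydroformylation of meso 3. The side-chain center is bought with 10.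

Key step: step 1

Remark: the acyl group on O5 is (R)-configured in the given structure, so (R)-2-methylbutanoic acid is used and is taken as a commercial, enantiopure compound.

**Route**

Step 1
Reactants: 1 furan; 2 vinylene carbonate (1,3-dioxol-2-one)
Product: 3 (1R,2S,3R,4S)-7-oxabicyclo[2.2.1]hept-5-ene-2,3-diyl carbonate (meso; carbonate ring endo, on the face away from the oxygen bridge)
Conditions: furan (excess, neat), BHT (cat.), sealed tube, 120 °C (or 12 kbar, 25 °C); endo isomer separated from exo by crystallisation or chromatography
Reagents that add atoms: none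
Why: Thermal, concerted, suprafacial [4+2] cycloaddition of the furan diene with the carbonate-activated Z-alkene, a Diels–Alder reaction of the same type as those of furan with other cyclic cis-dienophiles such as maleic anhydride. The carbocyclic six-membered ring is closed in this intermolecular [4+2] mode, both new sigma bonds (C2–C3 and C4–C5 in target numbering) forming in one transition state, while the furan ring persists as the oxygen-bridged 2,5-dihydrofuran and the dioxolanone ring is carried in unchanged. C3 and C4 come out cis because the Z geometry is locked in the five-membered carbonate and the addition is suprafacial, and the two bridgehead carbons (future C2 and C5) are set by the suprafacial addition across furan positions 2 and 5. The endo transition state places the carbonate anti to the oxygen bridge, which is the later trans relation of O4 and O5, whereas the exo adduct would lead to the 5-epimer. The only selectivity needed is therefore endo over exo, to be secured by kinetic control (lowest workable temperature, or high pressure, which should favour the more compact endo transition state) and by removal of the exo isomer; no regio- or enantioselectivity is required because both partners are symmetric and 3 is meso. The furan oxygen and the carbonate are the built-in helpers: the first stays as O5 when the bridge is opened in step 5, and the second is taken off in the same step.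

Step 2
Reactants: 3 meso endo adduct
Product: 4 (1S,2S,4R,5S,6R)-5,6-(carbonyldioxy)-7-oxabicyclo[2.2.1]heptane-2-carbaldehyde (formyl exo, carbonate endo)
Conditions: Rh(acac)(CO)2 (1 mol %), TangPhos [(1S,1'S,2R,2'R)-1,1'-di-tert-butyl-2,2'-biphospholane or its antipode, 1.2 mol %], CO/H2 (1:1, 10 bar), toluene, 60 °C
Reagents that add atoms: carbon monoxide, [C-]#[O+]
Why: Rhodium-catalysed asymmetric hydroformylation of a meso [2.2.1]-bicyclic alkene: the monovalent rhodium hydride adds syn from the open exo face (the endo face is screened by the carbonate), CO insertion and hydrogenolysis deliver the exo formyl group, and the chiral bisphospholane decides which of the two enantiotopic alkene carbons is formylated, which sets the new C1 stereocenter and with it the absolute sense of the whole ring (the ligand antipode that leads to 4 is to be fixed in a trial run with both).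

Step 3
Reactants: 4 exo aldehyde
Product: 5 (1S,2S,4R,5S,6R)-5,6-(carbonyldioxy)-7-oxabicyclo[2.2.1]heptane-2-carboxylic acid
Conditions: NaClO2, NaH2PO4, 2-methyl-2-butene, t-BuOH/H2O, 0 °C to rt
Reagents that add atoms: sodium chlorite, [Na+].[O-]Cl=O
Why: Pinnick oxidation, in which chlorous acid adds to the aldehyde and fragments to the acid and HOCl (scavenged by the alkene) in a buffered, weakly acidic medium that should leave the carbonate alone, cause no enolisation (hence no bridge opening) and touch no stereocenter.

Step 4
Reactants: 5 exo acid
Product: 6 methyl (1S,2S,4R,5S,6R)-5,6-(carbonyldioxy)-7-oxabicyclo[2.2.1]heptane-2-carboxylate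
Conditions: TMSCHN2, toluene/MeOH (4:1), 0 °C to rt
Reagents that add atoms: trimethylsilyldiazomethane, C[Si](C)(C)C=[N+]=[N-]
Why: Methyl esterification with trimethylsilyldiazomethane, in which the acid protonates the diazoalkane, methanol removes the silyl group and the carboxylate is O-methylated with loss of N2 under neutral conditions that leave the carbonate and all stereocenters alone.

Step 5
Reactants: 6 exo methyl ester
Product: 8 methyl (−)-shikimate, via methyl 3,4-O-carbonylshikimate 7 (not isolated)
Conditions: LiN(SiMe3)2 (1.1 equiv), THF, −78 to −20 °C; then MeOH, 0 °C to rt; AcOH quench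
Reagents that add atoms: none
Why: Base-induced E1cB opening of a 7-oxanorbornane-2-carboxylate, in which the ester enolate at C1 expels the bridge oxygen from the adjacent bridgehead C2 to give the C1=C2 enoate and the C5 alkoxide with C3, C4 and C5 untouched (the C1 stereocenter is erased as planned), after which the lithium methoxide formed on addition of methanol should transesterify the five-membered carbonate to dimethyl carbonate and the free cis-diol.

Step 6
Reactants: 8 methyl (−)-shikimate
Product: 9 methyl 3,4-O-(1-methoxyethylidene)shikimate (both epimers at the orthoester carbon)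
Conditions: MeC(OMe)3 (1.3 equiv), CSA (cat.), MeCN, rt; then Et3N
Reagents that add atoms: trimethyl orthoacetate, COC(C)(OC)OC
Why: Acid-catalysed orthoester exchange, in which only the cis-3,4-diol can close a strain-free five-membered cyclic orthoester (the same preference that makes 3,4-acetonides of shikimates form selectively), so O5 should stay free; the new orthoester carbon forms as a mixture of epimers, which is immaterial because this center disappears in step 8.

Step 7
Reactants: 9 3,4-orthoacetate; 10 (R)-2-methylbutanoic acid
Product: 11 methyl 3,4-O-(1-methoxyethylidene)-5-O-[(2R)-2-methylbutanoyl]shikimate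
Conditions: DCC (1.5 equiv), DMAP (0.2 equiv), CH2Cl2, 0 °C to rt
Reagents that add atoms: none
Why: Steglich esterification, in which the O-acylisourea of 10 is relayed by DMAP as the acylpyridinium ion to the only free hydroxyl (equatorial O5) under non-aqueous, weakly basic conditions that should keep the orthoester intact and cannot epimerise the alpha stereocenter of the acid (no ketene pathway), so both partners retain their configuration.

Step 8
Reactants: 11 5-O-acyl orthoacetate
Product: 12 methyl 3-O-acetyl-5-O-[(2R)-2-methylbutanoyl]shikimate (free 4-OH)
Conditions: AcOH/H2O (4:1), rt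
Reagents that add atoms: water, O
Why: Mild acid hydrolysis of a cyclic orthoester, in which loss of methanol gives the 1,3-dioxolan-2-ylium ion, water adds, and the hemi-orthoester should collapse under stereoelectronic control to the ester on the pseudo-axial allylic oxygen (O3) and the free equatorial hydroxyl (O4), as cis-fused orthoesters on six-membered rings generally do, while the acidic medium suppresses base-promoted acyl migration and leaves the other esters alone.

Step 9
Reactants: 12 3-acetate with free 4-OH
Product: 13 methyl (3R,4S,5R)-3-acetoxy-5-{[(2R)-2-methylbutanoyl]oxy}-4-(propanoyloxy)cyclohex-1-ene-1-carboxylate (target)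
Conditions: (EtCO)2O, pyridine, DMAP (cat.), CH2Cl2, 0 °C
Reagents that add atoms: propanoic anhydride, CCC(=O)OC(=O)CC
Why: DMAP-catalysed acylation of the remaining equatorial secondary alcohol with the anhydride, run cold and with excess reagent so that acylation should outrun any acetyl shift from O3 to O4; no stereocenter is touched.

**Compound list**

1 | furan | c1ccoc1 | starting material
2 | vinylene carbonate (1,3-dioxol-2-one) | O=C1OC=CO1 | starting material
3 | (1R,2S,3R,4S)-7-oxabicyclo[2.2.1]hept-5-ene-2,3-diyl carbonate (meso, endo) | O=C1O[C@@H]2[C@H](O1)[C@H]3O[C@@H]2C=C3 | intermediate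
4 | (1S,2S,4R,5S,6R)-5,6-(carbonyldioxy)-7-oxabicyclo[2.2.1]heptane-2-carbaldehyde (formyl exo) | O=C1O[C@@H]2[C@H](O1)[C@H]3O[C@@H]2C[C@@H]3C=O | intermediate
5 | (1S,2S,4R,5S,6R)-5,6-(carbonyldioxy)-7-oxabicyclo[2.2.1]heptane-2-carboxylic acid | O=C1O[C@@H]2[C@H](O1)[C@H]3O[C@@H]2C[C@@H]3C(=O)O | intermediate
6 | methyl (1S,2S,4R,5S,6R)-5,6-(carbonyldioxy)-7-oxabicyclo[2.2.1]heptane-2-carboxylate | O=C1O[C@@H]2[C@H](O1)[C@H]3O[C@@H]2C[C@@H]3C(=O)OC | intermediate
7 | methyl 3,4-O-carbonylshikimate [methyl (3R,4S,5R)-3,4-(carbonyldioxy)-5-hydroxycyclohex-1-ene-1-carboxylate] | O=C1O[C@@H]2[C@H](O1)C=C(C(=O)OC)C[C@H]2O | intermediate (not isolated)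
8 | methyl (−)-shikimate [methyl (3R,4S,5R)-3,4,5-trihydroxycyclohex-1-ene-1-carboxylate] | O[C@@H]1[C@H](O)C=C(C(=O)OC)C[C@H]1O | intermediate
9 | methyl 3,4-O-(1-methoxyethylidene)shikimate (orthoester carbon: both epimers) | COC1(C)O[C@@H]2[C@H](O1)C=C(C(=O)OC)C[C@H]2O | intermediate
10 | (R)-2-methylbutanoic acid | CC[C@@H](C)C(=O)O | starting material
11 | methyl 3,4-O-(1-methoxyethylidene)-5-O-[(2R)-2-methylbutanoyl]shikimate (orthoester carbon: both epimers) | COC1(C)O[C@@H]2[C@H](O1)C=C(C(=O)OC)C[C@H]2OC(=O)[C@H](C)CC | intermediate
12 | methyl 3-O-acetyl-5-O-[(2R)-2-methylbutanoyl]shikimate | O[C@@H]1[C@H](OC(C)=O)C=C(C(=O)OC)C[C@H]1OC(=O)[C@H](C)CC | intermediate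
13 | methyl (3R,4S,5R)-3-acetoxy-5-{[(2R)-2-methylbutanoyl]oxy}-4-(propanoyloxy)cyclohex-1-ene-1-carboxylate | CCC(=O)O[C@@H]1[C@H](OC(C)=O)C=C(C(=O)OC)C[C@H]1OC(=O)[C@H](C)CC | target

**Step count and risks**

Total step count: 9. Longest linear sequence: 9 steps (1 and 2 to 13 through 3, 4, 5, 6, 8, 9, 11 and 12).

Steps most likely to fail:

Step 2. The chiral rhodium hydride may discriminate poorly between the two enantiotopic alkene carbons, or the exo alkylrhodium intermediate may lose the bridge oxygen by beta-alkoxide elimination before CO insertion. The fallback sets out from 3 and uses a different carbon–carbon bond formation. Nickel-catalysed asymmetric hydrovinylation (ethylene at 1 atm, [(allyl)NiBr]2, a chiral phosphoramidite ligand, NaB[3,5-(CF3)2C6H3]4, CH2Cl2, −70 °C) should give the exo-vinyl compound (1S,2R,4R,5S,6R)-2-ethenyl-5,6-(carbonyldioxy)-7-oxabicyclo[2.2.1]heptane F1. Ozonolysis (O3, CH2Cl2/MeOH, −78 °C; then Me2S) cleaves the vinyl group to the aldehyde, and the fallback comes back to the route at 4.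

Step 5. The endo alpha-hydrogen of 6 is screened by the endo carbonate, so enolisation may be slow; forcing it with more base or heat invites gamma-deprotonation of the product, loss of the C3/C4 oxygens and aromatisation. The fallback sets out from 4 and opens the bridge at the aldehyde oxidation level, where the alpha-hydrogen is far more acidic. An amine base (DBU cat. or Et3N, CH2Cl2, 0 °C) should give the enal (3R,4S,5R)-3,4-(carbonyldioxy)-5-hydroxycyclohex-1-ene-1-carbaldehyde F2. Pinnick oxidation (NaClO2, NaH2PO4, 2-methyl-2-butene) gives the acid (3R,4S,5R)-3,4-(carbonyldioxy)-5-hydroxycyclohex-1-ene-1-carboxylic acid F3. Trimethylsilyldiazomethane then gives the methyl ester, and the fallback comes back to the route at 7, which is methanolysed (K2CO3 cat., MeOH) to 8 as in the second half of step 5.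

Step 8. The hemi-orthoester may collapse without regiocontrol, or the acetyl group may migrate between O3 and O4 during hydrolysis or in step 9, so that the acetate and the propanoate end up mixed over the two positions. The fallback sets out from 8 and places the two esters one at a time in the opposite order.
- 2,2-Dimethoxypropane and CSA (cat.) in acetone should give methyl 3,4-O-isopropylidene-shikimate F4.
- Steglich esterification with 10 (DCC, DMAP, CH2Cl2) gives methyl 3,4-O-isopropylidene-5-O-[(2R)-2-methylbutanoyl]shikimate F5.
- Aqueous trifluoroacetic acid at 0 °C removes the acetonide to the diol methyl 5-O-[(2R)-2-methylbutanoyl]shikimate F6.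
- Borinic acid-catalysed acylation (EtCOCl, Ph2BOCH2CH2NH2 cat., i-Pr2NEt, MeCN, rt), which activates the equatorial oxygen of a cis-diol, should give methyl 5-O-[(2R)-2-methylbutanoyl]-4-O-propanoylshikimate F7.
- Acetylation of the remaining allylic hydroxyl (Ac2O, pyridine, DMAP cat., 0 °C) brings the fallback back to the route at 13.

**Further compounds**

F1 | step 2 | (1S,2R,4R,5S,6R)-2-ethenyl-5,6-(carbonyldioxy)-7-oxabicyclo[2.2.1]heptane (vinyl exo) | O=C1O[C@@H]2[C@H](O1)[C@H]3O[C@@H]2C[C@@H]3C=C
F2 | step 5 | (3R,4S,5R)-3,4-(carbonyldioxy)-5-hydroxycyclohex-1-ene-1-carbaldehyde | O=C1O[C@@H]2[C@H](O1)C=C(C=O)C[C@H]2O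
F3 | step 5 | (3R,4S,5R)-3,4-(carbonyldioxy)-5-hydroxycyclohex-1-ene-1-carboxylic acid | O=C1O[C@@H]2[C@H](O1)C=C(C(=O)O)C[C@H]2O
F4 | step 8 | methyl 3,4-O-isopropylidene-shikimate | CC1(C)O[C@@H]2[C@H](O1)C=C(C(=O)OC)C[C@H]2O
F5 | step 8 | methyl 3,4-O-isopropylidene-5-O-[(2R)-2-methylbutanoyl]shikimate | CC1(C)O[C@@H]2[C@H](O1)C=C(C(=O)OC)C[C@H]2OC(=O)[C@H](C)CC
F6 | step 8 | methyl 5-O-[(2R)-2-methylbutanoyl]shikimate | O[C@@H]1[C@H](O)C=C(C(=O)OC)C[C@H]1OC(=O)[C@H](C)CC
F7 | step 8 | methyl 5-O-[(2R)-2-methylbutanoyl]-4-O-propanoylshikimate | CCC(=O)O[C@@H]1[C@H](O)C=C(C(=O)OC)C[C@H]1OC(=O)[C@H](C)CC
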